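**Plan**

- Retrosynthesis: the two 4-hydroxybenzoate ester C–O bonds are cut first, then the aryl–alkenyl bond at C5, and last the O1–C2 and C2–C3 bonds of the dihydrofuran ring, both at once.
- Enabling feature: C2, which carries the syringyl ring, has only O1 and C3 as ring neighbours. Ring B can therefore be closed by inserting this one benzylic carbon between the phenol oxygen and the exocyclic methide carbon (the later C3) of an ortho-quinone methide built on ring A.
- Forward: ring A is carried as sulfone 6 (from 5-bromo-o-vanillin) and the C2 unit as thiolanium salt 14 (from syringaldehyde and a C2-symmetric thiolane). Their [4+1] union closes ring B; the propenol chain is then coupled at C5, all silyl groups are removed and both primary alcohols are esterified.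
- Stereochemistry: the centre of racemic 6 is erased in the planar methide. C2 is set by the face-selective (2S,5S)-2,5-dimethylthiolanium benzylide and C3 by the trans-selective annulation, giving (2S,3R). The E alkene comes from the E-alkenylboronate.

Key step: step 11

Assumption: the benzylide of this thiolane is taken to react on the same face as in its benzylidene transfer to aldehydes, where the (2R,5R)-sulfide gives the (S)-configured epoxide carbon. At C2 of the dihydrobenzofuran the CIP ranks of aryl and the new C–C partner are exchanged, so that face corresponds to (2R), and the (2S,5S)-sulfide (from (2R,5R)-hexane-2,5-diol) is therefore used.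

**Route**

Step 1
Reactants: 1 5-bromo-2-hydroxy-3-methoxybenzaldehyde
Product: 2 4-bromo-2-ethenyl-6-methoxyphenol
Conditions: Ph3PCH3Br (2.5 equiv), KOtBu (2.5 equiv), THF, 0 °C to rt
Reagents that add atoms: methyltriphenylphosphonium bromide, C[P+](c1ccccc1)(c1ccccc1)c1ccccc1.[Br-]
Why: Wittig methylenation, in which an excess of the unstabilised ylide first forms the phenoxide and then converts the aldehyde into the vinyl group, as is routine for salicylaldehydes.

Step 2
Reactants: 2 4-bromo-2-ethenyl-6-methoxyphenol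
Product: 3 rac-1-(5-bromo-2-hydroxy-3-methoxyphenyl)ethane-1,2-diol
Conditions: K2OsO4·2H2O (2 mol %), NMO (1.5 equiv), acetone/H2O 4:1, rt
Reagents that add atoms: N-methylmorpholine N-oxide, C[N+]1([O-])CCOCC1; water, O
Why: Catalytic osmium dihydroxylation with NMO as terminal oxidant adds two hydroxyl groups syn to the electron-rich styrene; the new centre may be racemic because it is erased in step 11.

Step 3
Reactants: 3 rac-1-(5-bromo-2-hydroxy-3-methoxyphenyl)ethane-1,2-diol
Product: 4 rac-4-bromo-2-[2-(tert-butyldiphenylsilyloxy)-1-hydroxyethyl]-6-methoxyphenol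
Conditions: TBDPSCl (1.05 equiv), imidazole (2 equiv), CH2Cl2/THF, 0 °C
Reagents that add atoms: tert-butyl(chloro)diphenylsilane, CC(C)(C)[Si](Cl)(c1ccccc1)c1ccccc1
Why: Imidazole-mediated silylation with the bulky chlorosilane should take the primary hydroxyl ahead of the secondary benzylic hydroxyl and the hydrogen-bonded, doubly ortho-substituted phenol; TBDPS is chosen because it withstands the acid of step 4.

Step 4
Reactants: 4 rac-4-bromo-2-[2-(tert-butyldiphenylsilyloxy)-1-hydroxyethyl]-6-methoxyphenol
Product: 6 rac-4-bromo-2-[2-(tert-butyldiphenylsilyloxy)-1-(4-methylphenylsulfonyl)ethyl]-6-methoxyphenol, via ortho-hydroxybenzylic cation 5 (not isolated)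
Conditions: TolSO2Na (2 equiv), TsOH·H2O (1.5 equiv), CH2Cl2, rt
Reagents that add atoms: sodium 4-methylbenzenesulfinate, Cc1ccc(S(=O)[O-])cc1.[Na+]
Why: Under TsOH the benzylic hydroxyl of the ortho-hydroxybenzyl alcohol ionises with loss of water to the ortho-hydroxy-stabilised benzylic cation 5 (the O-protonated form of the ring-A quinone methide), which the sulfinate captures at carbon through sulfur in an SN1-type substitution, the standard preparation of 2-(1-sulfonylalkyl)phenols; the centre formed is racemic and is erased in step 11.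

Step 5
Reactants: 7 (2R,5R)-hexane-2,5-diol
Product: 8 (2R,5R)-hexane-2,5-diyl dimethanesulfonate
Conditions: MsCl (2.5 equiv), Et3N (3 equiv), CH2Cl2, −20 to 0 °C
Reagents that add atoms: methanesulfonyl chloride, CS(=O)(=O)Cl
Why: Mesylation of both secondary alcohols takes place at oxygen, so both carbon centres keep their configuration.

Step 6
Reactants: 8 (2R,5R)-hexane-2,5-diyl dimethanesulfonate
Product: 9 (2S,5S)-2,5-dimethylthiolane
Conditions: Na2S·9H2O (1.3 equiv), DMSO, rt; pentane extraction, distillation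
Reagents that add atoms: sodium sulfide, [Na+].[Na+].[S-2]
Why: Double SN2 displacement by sulfide closes the thiolane with inversion at both centres, turning the (2R,5R)-dimesylate into the (2S,5S)-thiolane.

Step 7
Reactants: 10 4-hydroxy-3,5-dimethoxybenzaldehyde (syringaldehyde)
Product: 11 3,5-dimethoxy-4-(triisopropylsilyloxy)benzaldehyde
Conditions: TIPSCl (1.3 equiv), imidazole (2.5 equiv), DMF, rt to 40 °C
Reagents that add atoms: chlorotri(propan-2-yl)silane, CC(C)[Si](Cl)(C(C)C)C(C)C
Why: Phenol silylation; the TIPS ether is chosen because it should withstand carbonate base and the ylide, yet falls together with the alkyl silyl ethers in step 13.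

Step 8
Reactants: 11 3,5-dimethoxy-4-(triisopropylsilyloxy)benzaldehyde
Product: 12 [3,5-dimethoxy-4-(triisopropylsilyloxy)phenyl]methanol
Conditions: NaBH4 (1 equiv), MeOH/THF, 0 °C
Reagents that add atoms: none
Why: Borohydride reduction of the aryl aldehyde to the benzylic alcohol, which leaves the aryl silyl ether untouched.

Step 9
Reactants: 12 [3,5-dimethoxy-4-(triisopropylsilyloxy)phenyl]methanol
Product: 13 [4-(bromomethyl)-2,6-dimethoxyphenoxy]triisopropylsilane
Conditions: CBr4 (1.3 equiv), PPh3 (1.3 equiv), CH2Cl2, 0 °C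
Reagents that add atoms: tetrabromomethane, BrC(Br)(Br)Br
Why: Appel bromination converts the electron-rich benzylic alcohol into the bromide under neutral conditions that spare the aryl silyl ether.

Step 10
Reactants: 9 (2S,5S)-2,5-dimethylthiolane; 13 [4-(bromomethyl)-2,6-dimethoxyphenoxy]triisopropylsilane
Product: 14 (2S,5S)-1-[3,5-dimethoxy-4-(triisopropylsilyloxy)benzyl]-2,5-dimethylthiolan-1-ium trifluoromethanesulfonate
Conditions: 9 (1.2 equiv), AgOTf (1.05 equiv), CH2Cl2, 0 °C to rt, dark; filtration
Reagents that add atoms: silver trifluoromethanesulfonate, [Ag+].[O-]S(=O)(=O)C(F)(F)F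
Why: S-Alkylation of the sulfide, driven by precipitation of AgBr; the C2 symmetry of the sulfide makes its two lone pairs equivalent, so a single salt forms, and triflate is used so that no fluoride-releasing counter-ion meets the aryl silyl ether.

Step 11
Reactants: 6 rac-4-bromo-2-[2-(tert-butyldiphenylsilyloxy)-1-(4-methylphenylsulfonyl)ethyl]-6-methoxyphenol; 14 (2S,5S)-1-[3,5-dimethoxy-4-(triisopropylsilyloxy)benzyl]-2,5-dimethylthiolan-1-ium trifluoromethanesulfonate
Product: 18 (2S,3R)-5-bromo-3-[(tert-butyldiphenylsilyloxy)methyl]-2-[3,5-dimethoxy-4-(triisopropylsilyloxy)phenyl]-7-methoxy-2,3-dihydro-1-benzofuran, via ortho-quinone methide 15 (not isolated), via sulfonium benzylide 16 (not isolated), via anti betaine 17 (not isolated)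
Conditions: 14 (1.5 equiv), Cs2CO3 (3.5 equiv), CH2Cl2, −20 °C; slow addition of 6; then to rt
Reagents that add atoms: none
Why: Cs2CO3 converts phenol 6 into its phenoxide, which expels 4-methylbenzenesulfinate (erasing the racemic centre) to give planar methide 15, and deprotonates salt 14 to benzylide 16; the ylide carbon adds to the exocyclic methide carbon, forming C2–C3 and restoring the aromaticity of ring A in betaine 17, and the phenoxide then displaces the neutral thiolane, forming O1–C2. The closest known reaction is the formal [4+1] annulation of ortho-quinone methides, released in situ from 2-(1-sulfonylalkyl)phenols, with sulfonium ylides, which gives trans-2,3-dihydrobenzofurans. Ring B closes by a 5-exo-tet SN2 displacement at the sulfonium-bearing benzylic carbon, with inversion at C2. C2 is controlled by the C2-symmetric thiolanium: the ylide aryl group turns away from the ring and the methyl group cis to the ylide carbon shields one face, so the methide is engaged on the other face, and after the invertive closure the (2S,5S)-sulfide should deliver (2S). C3 is set in the same C–C bond formation, relative to C2, by the approach that places aryl and CH2OSi anti in 17, the betaine that can close without eclipsing these groups and leads to the trans ring. The step needs ylide face selectivity, secured by the sulfide, trans selectivity, secured by the anti betaine, and capture of 15 before its 1,5-hydrogen shift to a vinyl phenol, secured by adding 6 slowly to an excess of the electron-rich, strongly nucleophilic benzylide at low temperature.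

Step 12
Reactants: 18 (2S,3R)-5-bromo-3-[(tert-butyldiphenylsilyloxy)methyl]-2-[3,5-dimethoxy-4-(triisopropylsilyloxy)phenyl]-7-methoxy-2,3-dihydro-1-benzofuran; 19 (E)-tert-butyldimethyl{[3-(4,4,5,5-tetramethyl-1,3,2-dioxaborolan-2-yl)prop-2-en-1-yl]oxy}silane
Product: 20 (2S,3R)-5-[(E)-3-(tert-butyldimethylsilyloxy)prop-1-enyl]-3-[(tert-butyldiphenylsilyloxy)methyl]-2-[3,5-dimethoxy-4-(triisopropylsilyloxy)phenyl]-7-methoxy-2,3-dihydro-1-benzofuran
Conditions: 19 (1.3 equiv), PdCl2(dppf) (5 mol %; dppf = 1,1'-bis(diphenylphosphino)ferrocene), K3PO4 (3 equiv), 1,4-dioxane/H2O 5:1, 70 °C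
Reagents that add atoms: none
Why: Suzuki–Miyaura coupling (oxidative addition of zerovalent palladium into the unhindered aryl bromide, transmetalation of the alkenylboronate, reductive elimination) keeps the E geometry and leaves the two ring stereocentres untouched; partial loss of the aryl silyl ether here would be inconsequential because step 13 removes it.

Step 13
Reactants: 20 (2S,3R)-5-[(E)-3-(tert-butyldimethylsilyloxy)prop-1-enyl]-3-[(tert-butyldiphenylsilyloxy)methyl]-2-[3,5-dimethoxy-4-(triisopropylsilyloxy)phenyl]-7-methoxy-2,3-dihydro-1-benzofuran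
Product: 21 4-[(2S,3R)-3-(hydroxymethyl)-5-[(E)-3-hydroxyprop-1-enyl]-7-methoxy-2,3-dihydro-1-benzofuran-2-yl]-2,6-dimethoxyphenol
Conditions: TBAF (5 equiv), THF, 0 °C to rt
Reagents that add atoms: none
Why: Fluoride-mediated desilylation removes the aryl TIPS, allylic TBS and primary TBDPS ethers in one operation without touching either stereocentre.

Step 14
Reactants: 21 4-[(2S,3R)-3-(hydroxymethyl)-5-[(E)-3-hydroxyprop-1-enyl]-7-methoxy-2,3-dihydro-1-benzofuran-2-yl]-2,6-dimethoxyphenol; 22 4-hydroxybenzoic acid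
Product: 23 [(2S,3R)-2-(4-hydroxy-3,5-dimethoxyphenyl)-5-[(E)-3-(4-hydroxybenzoyloxy)prop-1-enyl]-7-methoxy-2,3-dihydro-1-benzofuran-3-yl]methyl 4-hydroxybenzoate (quiquesetinerviusin B)
Conditions: 22 (3 equiv), PPh3 (3 equiv), DIAD (3 equiv), THF, 0 °C to rt
Reagents that add atoms: none
Why: Mitsunobu esterification, in which the two primary alcohols are activated as oxyphosphonium ions and displaced by the carboxylate, which is far more acidic than any phenol present, so the known chemoselective esterification of phenolic acids with phenol-bearing alcohols applies without protection; no stereocentre is involved.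

**Compound list**

1 | 5-bromo-2-hydroxy-3-methoxybenzaldehyde (5-bromo-o-vanillin) | COc1cc(Br)cc(C=O)c1O | starting material
2 | 4-bromo-2-ethenyl-6-methoxyphenol | COc1cc(Br)cc(C=C)c1O | intermediate
3 | rac-1-(5-bromo-2-hydroxy-3-methoxyphenyl)ethane-1,2-diol | COc1cc(Br)cc(C(O)CO)c1O | intermediate
4 | rac-4-bromo-2-[2-(tert-butyldiphenylsilyloxy)-1-hydroxyethyl]-6-methoxyphenol | COc1cc(Br)cc(C(O)CO[Si](c2ccccc2)(c2ccccc2)C(C)(C)C)c1O | intermediate
5 | 1-(5-bromo-2-hydroxy-3-methoxyphenyl)-2-(tert-butyldiphenylsilyloxy)ethan-1-ylium (ortho-hydroxybenzylic cation, the O-protonated form of the ring-A quinone methide) | COc1cc(Br)cc([CH+]CO[Si](c2ccccc2)(c2ccccc2)C(C)(C)C)c1O | intermediate (not isolated)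
6 | rac-4-bromo-2-[2-(tert-butyldiphenylsilyloxy)-1-(4-methylphenylsulfonyl)ethyl]-6-methoxyphenol | COc1cc(Br)cc(C(CO[Si](c2ccccc2)(c2ccccc2)C(C)(C)C)S(=O)(=O)c2ccc(C)cc2)c1O | intermediate
7 | (2R,5R)-hexane-2,5-diol | C[C@@H](O)CC[C@@H](C)O | starting material
8 | (2R,5R)-hexane-2,5-diyl dimethanesulfonate | C[C@@H](OS(C)(=O)=O)CC[C@@H](C)OS(C)(=O)=O | intermediate
9 | (2S,5S)-2,5-dimethylthiolane | C[C@H]1CC[C@H](C)S1 | intermediate
10 | 4-hydroxy-3,5-dimethoxybenzaldehyde (syringaldehyde) | COc1cc(C=O)cc(OC)c1O | starting material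
11 | 3,5-dimethoxy-4-(triisopropylsilyloxy)benzaldehyde | COc1cc(C=O)cc(OC)c1O[Si](C(C)C)(C(C)C)C(C)C | intermediate
12 | [3,5-dimethoxy-4-(triisopropylsilyloxy)phenyl]methanol | COc1cc(CO)cc(OC)c1O[Si](C(C)C)(C(C)C)C(C)C | intermediate
13 | [4-(bromomethyl)-2,6-dimethoxyphenoxy]triisopropylsilane | COc1cc(CBr)cc(OC)c1O[Si](C(C)C)(C(C)C)C(C)C | intermediate
14 | (2S,5S)-1-[3,5-dimethoxy-4-(triisopropylsilyloxy)benzyl]-2,5-dimethylthiolan-1-ium trifluoromethanesulfonate | C[C@H]1CC[C@H](C)[S+]1Cc1cc(OC)c(O[Si](C(C)C)(C(C)C)C(C)C)c(OC)c1.[O-]S(=O)(=O)C(F)(F)F | intermediate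
15 | (E)-4-bromo-6-[2-(tert-butyldiphenylsilyloxy)ethylidene]-2-methoxycyclohexa-2,4-dien-1-one (ortho-quinone methide of ring A; E geometry expected) | COC1=CC(Br)=CC(/C1=O)=C\CO[Si](c1ccccc1)(c1ccccc1)C(C)(C)C | intermediate (not isolated)
16 | sulfonium benzylide: [3,5-dimethoxy-4-(triisopropylsilyloxy)phenyl][(2S,5S)-2,5-dimethylthiolan-1-ium-1-yl]methanide | C[C@H]1CC[C@H](C)[S+]1[CH-]c1cc(OC)c(O[Si](C(C)C)(C(C)C)C(C)C)c(OC)c1 | intermediate (not isolated)
17 | anti betaine: 4-bromo-2-[(2R,3R)-1-(tert-butyldiphenylsilyloxy)-3-[3,5-dimethoxy-4-(triisopropylsilyloxy)phenyl]-3-[(2S,5S)-2,5-dimethylthiolan-1-ium-1-yl]propan-2-yl]-6-methoxyphenolate | COc1cc(cc(OC)c1O[Si](C(C)C)(C(C)C)C(C)C)[C@H]([S+]1[C@@H](C)CC[C@@H]1C)[C@@H](CO[Si](c1ccccc1)(c1ccccc1)C(C)(C)C)c1cc(Br)cc(OC)c1[O-] | intermediate (not isolated)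
18 | (2S,3R)-5-bromo-3-[(tert-butyldiphenylsilyloxy)methyl]-2-[3,5-dimethoxy-4-(triisopropylsilyloxy)phenyl]-7-methoxy-2,3-dihydro-1-benzofuran (trans) | COc1cc([C@H]2Oc3c(OC)cc(Br)cc3[C@@H]2CO[Si](c2ccccc2)(c2ccccc2)C(C)(C)C)cc(OC)c1O[Si](C(C)C)(C(C)C)C(C)C | intermediate
19 | (E)-tert-butyldimethyl{[3-(4,4,5,5-tetramethyl-1,3,2-dioxaborolan-2-yl)prop-2-en-1-yl]oxy}silane | CC(C)(C)[Si](C)(C)OC/C=C/B1OC(C)(C)C(C)(C)O1 | starting material
20 | (2S,3R)-5-[(E)-3-(tert-butyldimethylsilyloxy)prop-1-enyl]-3-[(tert-butyldiphenylsilyloxy)methyl]-2-[3,5-dimethoxy-4-(triisopropylsilyloxy)phenyl]-7-methoxy-2,3-dihydro-1-benzofuran | COc1cc([C@H]2Oc3c(OC)cc(/C=C/CO[Si](C)(C)C(C)(C)C)cc3[C@@H]2CO[Si](c2ccccc2)(c2ccccc2)C(C)(C)C)cc(OC)c1O[Si](C(C)C)(C(C)C)C(C)C | intermediate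
21 | 4-[(2S,3R)-3-(hydroxymethyl)-5-[(E)-3-hydroxyprop-1-enyl]-7-methoxy-2,3-dihydro-1-benzofuran-2-yl]-2,6-dimethoxyphenol | COc1cc([C@H]2Oc3c(OC)cc(/C=C/CO)cc3[C@@H]2CO)cc(OC)c1O | intermediate
22 | 4-hydroxybenzoic acid | OC(=O)c1ccc(O)cc1 | starting material
23 | quiquesetinerviusin B: [(2S,3R)-2-(4-hydroxy-3,5-dimethoxyphenyl)-5-[(E)-3-(4-hydroxybenzoyloxy)prop-1-enyl]-7-methoxy-2,3-dihydro-1-benzofuran-3-yl]methyl 4-hydroxybenzoate | COc1cc([C@H]2Oc3c(OC)cc(/C=C/COC(=O)c4ccc(O)cc4)cc3[C@@H]2COC(=O)c2ccc(O)cc2)cc(OC)c1O | target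

**Step count and risks**

Total step count: 14. Longest linear sequence: 8 steps (1 → 2 → 3 → 4 → 6 → 18 → 20 → 21 → 23; the branch 10 → 11 → 12 → 13 → 14 → 18 → 23 is equally long).

Steps most likely to fail:

Step 11. The methide may tautomerise by a 1,5-hydrogen shift, or dimerise, before the ylide adds. Face discrimination at the ylide, or the anti/syn preference in the C–C bond formation, may also be too low, which would erode enantiomeric and diastereomeric purity. If only the sense of induction is opposite, the antipodal sulfide from (2S,5S)-hexane-2,5-diol is used in the same way. The fallback replaces reagent control by resolution; it sets out from 13 and 6 and returns at 18. Alkylation of tetrahydrothiophene with 13 (AgOTf, CH2Cl2) would give the achiral salt 1-[3,5-dimethoxy-4-(triisopropylsilyloxy)benzyl]thiolan-1-ium trifluoromethanesulfonate F1. Its reaction with 6 under the conditions of step 11 should give the trans-dihydrobenzofuran as the racemate, that is 18 together with its mirror image, the (2R,3S)-configured dihydrobenzofuran F2. Preparative chromatography on a chiral stationary phase (for example cellulose tris(3,5-dimethylphenylcarbamate)) would separate 18 from F2, and the route continues with step 12.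

Step 14. A phenol may be O-alkylated by the activated cinnamyl alcohol, the cinnamyl terminus may undergo allylic transposition, or the second esterification may stall. The fallback uses the alcohols as nucleophiles and masks the phenols temporarily; it sets out from 21 and returns at 23. Selective acetylation of the phenoxide (Ac2O, 1.1 equiv, aqueous NaOH, THF, 0 °C) would give 4-[(2S,3R)-3-(hydroxymethyl)-5-[(E)-3-hydroxyprop-1-enyl]-7-methoxy-2,3-dihydro-1-benzofuran-2-yl]-2,6-dimethoxyphenyl acetate F3. Acylation of both alcohols with commercial 4-acetoxybenzoyl chloride (pyridine, CH2Cl2, 0 °C) would give the triacetate [(2S,3R)-2-(4-acetoxy-3,5-dimethoxyphenyl)-5-[(E)-3-(4-acetoxybenzoyloxy)prop-1-enyl]-7-methoxy-2,3-dihydro-1-benzofuran-3-yl]methyl 4-acetoxybenzoate F4. Aminolysis of the three aryl acetates with pyrrolidine at rt, which leaves alkyl benzoates intact, would then give 23.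

Step 4. Under acid the benzylic cation may lose a proton to give the silyl enol ether and cyclise to a benzofuran, or the silyl ether may be cleaved, before sulfinate captures the cation. The fallback introduces sulfur under neutral conditions and oxidises afterwards; it sets out from 4 and returns at 6. Mitsunobu thioetherification of the benzylic alcohol of 4 with 4-methylbenzenethiol (PPh3, DIAD, THF, 0 °C) would give rac-4-bromo-2-[2-(tert-butyldiphenylsilyloxy)-1-(4-methylphenylsulfanyl)ethyl]-6-methoxyphenol F5. Oxidation with mCPBA (2.2 equiv, CH2Cl2, 0 °C) would convert the sulfide into sulfone 6.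

Further compounds
F1 | step 11 | 1-[3,5-dimethoxy-4-(triisopropylsilyloxy)benzyl]thiolan-1-ium trifluoromethanesulfonate | COc1cc(C[S+]2CCCC2)cc(OC)c1O[Si](C(C)C)(C(C)C)C(C)C.[O-]S(=O)(=O)C(F)(F)F
F2 | step 11 | (2R,3S)-5-bromo-3-[(tert-butyldiphenylsilyloxy)methyl]-2-[3,5-dimethoxy-4-(triisopropylsilyloxy)phenyl]-7-methoxy-2,3-dihydro-1-benzofuran (enantiomer of 18) | COc1cc([C@@H]2Oc3c(OC)cc(Br)cc3[C@H]2CO[Si](c2ccccc2)(c2ccccc2)C(C)(C)C)cc(OC)c1O[Si](C(C)C)(C(C)C)C(C)C
F3 | step 14 | 4-[(2S,3R)-3-(hydroxymethyl)-5-[(E)-3-hydroxyprop-1-enyl]-7-methoxy-2,3-dihydro-1-benzofuran-2-yl]-2,6-dimethoxyphenyl acetate | COc1cc([C@H]2Oc3c(OC)cc(/C=C/CO)cc3[C@@H]2CO)cc(OC)c1OC(C)=O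
F4 | step 14 | [(2S,3R)-2-(4-acetoxy-3,5-dimethoxyphenyl)-5-[(E)-3-(4-acetoxybenzoyloxy)prop-1-enyl]-7-methoxy-2,3-dihydro-1-benzofuran-3-yl]methyl 4-acetoxybenzoate | COc1cc([C@H]2Oc3c(OC)cc(/C=C/COC(=O)c4ccc(OC(C)=O)cc4)cc3[C@@H]2COC(=O)c2ccc(OC(C)=O)cc2)cc(OC)c1OC(C)=O
F5 | step 4 | rac-4-bromo-2-[2-(tert-butyldiphenylsilyloxy)-1-(4-methylphenylsulfanyl)ethyl]-6-methoxyphenol | COc1cc(Br)cc(C(CO[Si](c2ccccc2)(c2ccccc2)C(C)(C)C)Sc2ccc(C)cc2)c1O
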